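Adding two columns is the easy step: at the last reading of the south-east run, 18.4% of target and 37.2% of dissolved substrate, both as fractions of the solid charged, make 55.6%. I call this the ceiling of the solution, assuming that the rest of the charge is by then lost for good; any solid still waiting in that rest makes the reading low.

| flask | solid substrate | partner | protic impurity | remark | time |
|---|---|---|---|---|---|
| north | 20 mM | 15 mM | 10 mM | run made earlier |  |
| south-east | 20 mM | 22 mM | 10 mM | run made earlier |  |
| flask | 20 mM | 30.0 mM | 10.0 mM |  | 20 h |

| run | time / h | target / % | dissolved substrate / % |
|---|---|---|---|
| north | 1.33 | 2.1 | 17.9 |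
| north | 2.00 | 4.8 | 21.4 |
| north | 3.00 | 6.4 | 27.6 |
| north | 5.00 | 10.4 | 33.2 |
| north | 6.00 | 11.4 | 33.4 |
| north | 10.0 | 13.7 | 36.3 |
| north | 15.0 | 15.1 | 37.7 |
| south-east | 0.833 | 1.7 | 12.5 |
| south-east | 2.50 | 6.8 | 25.3 |
| south-east | 5.00 | 13.1 | 31.6 |
| south-east | 6.00 | 14.1 | 32.7 |
| south-east | 10.0 | 17.0 | 36.4 |
| south-east | 12.0 | 17.3 | 36.7 |
| south-east | 15.0 | 18.4 | 37.2 |

(readings scatter by 0.5 percentage points)

- solid substrate is a solid; its amount is given per volume of the solution
- what was read earlier has a scatter of 0.5 percentage points, one standard deviation
- at the start none of the solid substrate is in solution
- dissolved substrate means what is dissolved; the solid is not counted in it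

- target at 20 h, in percent of the solid substrate charged
- concentration of dissolved substrate in solution at 20 h, in percent of saturation

Dissolved substrate levels off alike in north and south-east although the partner differs, and I read the mean of the last readings, 37.5%, as the saturated fraction. While solid remains, fresh dissolving pays for new target and the dissolved fraction can stay there; once the solid is out, the two columns trade point for point. Control therefore changes hands at the crossing target, the ceiling minus the saturated fraction, 18.1%: above it, the ceiling taken as unchanged, each further point of target comes out of the dissolved fraction.

For the flask, with 30.0 mM of partner, a straight line through the last target readings of north and south-east gives me 22.2%, which is more than the crossing, so I expect the solid to be out and 33.4% dissolved, or 89.3% of saturation. The forecast says 22.5% and 99%, holding that “by 20 h the solution is essentially saturated”. The flask gives 21.1% of target and 91.7% of saturation, and at 20.0 h it holds 0% solid and 34.8% dissolved substrate, its target 3 percentage points past the crossing.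

    2 partner → self-condensation product (k = 0.160 M⁻¹ min⁻¹)
    solid substrate ⇌ dissolved substrate, rate k2*(cs2 - [dissolved substrate]) while solid is left; crystals form when [dissolved substrate] > cs2 (solubility = 7.60 mM, k = 0.00900 min⁻¹)
    solid substrate + protic impurity → quenched substrate (k = 0.830 M⁻¹ min⁻¹)
    dissolved substrate + partner → target (k = 0.270 M⁻¹ min⁻¹)
    partner → side product (k = 0.00240 min⁻¹)

The neighbouring flask is the same charge with 18 mM of partner. The same straight line gives it 16.5% of target, which is less than the crossing, so I expect its dissolved fraction to stay at the saturated 37.5%. At 20.0 h this neighbour holds 16.7% of target beside 37.8% of dissolved substrate, together 54.5%, less than the ceiling, with 0% solid, and the partner, its limiting reagent, is down to 0.26%.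

The data stem from a simulated flask with made-up constants; noise was put on by code.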